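- Time comes first: at 8.7 h Tuesday's run has made 0.1741 M of product, and Thursday's run, charged with 0.200 M of product as well, has gained 0.176 M, so I follow the slowing by the clock and not by the product present.

| flask | starting material | coupling partner | free catalyst | product | time |
|---|---|---|---|---|---|
| Tuesday's | 0.400 M | 1.00 M | 0.0200 M |  |  |
| Sunday's | 0.600 M | 1.00 M | 0.0200 M |  |  |
| Saturday's | 0.400 M | 1.50 M | 0.0200 M |  |  |
| Thursday's | 0.400 M | 1.00 M | 0.0200 M | 0.200 M |  |
| Friday's | 0.400 M | 3.00 M | 0.0600 M |  | 8.7 h |

| run | time / h | [product] / M |
|---|---|---|
| Tuesday's run | 0.35 | 0.0208 |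
| Tuesday's run | 0.66 | 0.0316 |
| Tuesday's run | 1.3 | 0.0590 |
| Tuesday's run | 2.4 | 0.0899 |
| Tuesday's run | 4.6 | 0.1306 |
| Tuesday's run | 8.7 | 0.1741 |
| Sunday's run | 0.35 | 0.0263 |
| Sunday's run | 0.66 | 0.0439 |
| Sunday's run | 1.3 | 0.0826 |
| Sunday's run | 2.4 | 0.1361 |
| Sunday's run | 4.6 | 0.1934 |
| Sunday's run | 8.7 | 0.2542 |
| Saturday's run | 0.35 | 0.0287 |
| Saturday's run | 0.66 | 0.0495 |
| Saturday's run | 1.3 | 0.0820 |
| Saturday's run | 2.4 | 0.1281 |
| Saturday's run | 4.6 | 0.1796 |
| Saturday's run | 8.7 | 0.2356 |
| Thursday's run | 0.35 | 0.2184 |
| Thursday's run | 0.66 | 0.2341 |
| Thursday's run | 1.3 | 0.2615 |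
| Thursday's run | 2.4 | 0.2922 |
| Thursday's run | 4.6 | 0.3334 |
| Thursday's run | 8.7 | 0.3763 |

(scatter of a reading: 0.002 M)

- Overall: starting material + coupling partner -> product, with free catalyst as catalyst.
- Constant volume, constant temperature.
- "The second partner" is coupling partner.
- An order is taken over about fifteen percent of the charge, up and down.

1. order of the initial rate in [starting material], near the charge of the Tuesday's run, the rate being that where two percent of its starting material are product (one fixed amount of product, the same in the runs compared)
2. order of the initial rate in [coupling partner], near the charge of the Tuesday's run, the rate being that where two percent of its starting material are product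
3. product in the Friday's run at 8.7 h, as a share of the starting material charged

- I try the simplest rate, k[free catalyst][starting material][coupling partner]. I take [coupling partner]/[starting material] now, divide it by the same ratio at the start, take the logarithm, and divide by the starting difference [coupling partner] − [starting material].
- I call this the dose, here Tuesday's at 8.7 h, 0.633 /M: under that rate it equals k times the area under [free catalyst] against time, so it measures the work the catalyst has delivered.
- At 8.7 h the dose reads 0.633 /M in Tuesday's run, 0.644 /M in Sunday's, 0.653 /M in Saturday's and 0.645 /M in Thursday's, so I reckon on order one in each partner.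
- If free catalyst dies in pairs, [free catalyst] falls as one over (1 + at), the dose is A ln(1 + at), and the reciprocal of the dose rate climbs on a straight line against time.
- Tuesday's dose at 2.4 h is 0.267 /M. The mean dose rates before and after that reading are 0.111 /M/h and 0.0581 /M/h, placed at the middle of each stretch. Their reciprocals give the line a slope of 1.89 M; the slope over the line's intercept gives a = 0.282 /h, and Tuesday's dose at 8.7 h then gives A = 0.511 /M.
- Friday's run has 3.00 times the catalyst, and no run tests that change, so I assume a scales with the charge, to 0.845 /h, with A unchanged. The dose at 8.7 h is then 1.09 /M.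
- Starting material is the limiting reagent in Friday's run, 0.400 M against 3.00 M, and that dose turns 94.8 % of it.
- The forecast says “the slowdown follows clock time: the catalyst is dying”, and gives orders 0.75 and 0.9 with 90 %; its share lies below mine, and its orders lie below the one I reckon on.
- The simulation gives orders 1.1 and 1.0, with 97.3 % in Friday's run.

    free catalyst + starting material + coupling partner → product + free catalyst (13.28 /M²/h)
    2 free catalyst → 2 spent catalyst (12.42 /M/h)
    free catalyst + impurity → spent catalyst

- In Friday's run the impurity, 0.00908 M, takes its share of free catalyst at once, a step that barely moves the share made. Coupling and the pairwise loss then run together while free catalyst remains. The dose read from 97.3 % is 1.33 /M, twice Tuesday's 0.633 /M. In Saturday's run, half-turned starting material means a dose of 0.500 /M, which Tuesday's curve places at 5.89 h, and the run reaches it at 5.70 h.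

The runs are simulated with made-up constants; the scatter is artificial.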